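**Assumption:** the target is an achiral flavone with no stereocentre, so no stereocontrol is needed; it is drawn and isolated as the free hydrogen sulfate.

## Retrosynthetic overview

1. Target 14 comes from hispidulin 13 by 7-O-sulfation in the last step (7-OH is the most acidic phenol).
2. 13 comes from 1,3-diketone 10. Ring C is the only ring made and is closed last by O1–C2 cyclodehydration; O1 is the only benzyl-protected oxygen on ring A, which fixes 6-OMe rather than 8-OMe.
3. 10 comes from the key C2–C3 bond: aldehyde 9 acts as an acyl anion (Breslow intermediate) and α-chloroketone 8 as an enolonium equivalent, so two electrophilic carbons are joined.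
4. 8 comes from 5 by directed ortho-lithiation and chloroacetylation; 5 comes from 2-methoxyresorcinol 1 by MOM protection, steric C–H borylation/oxidation (installs the future O1) and benzylation.
5. Rings A and B are bought as arenes.

## Route

Step 1
Reactants: 1 2-methoxyresorcinol (2-methoxybenzene-1,3-diol)
Product: 2 2-methoxy-1,3-bis(methoxymethoxy)benzene
Conditions: NaH (2.4 equiv), MOMCl (2.4 equiv), DMF, 0 °C → rt
Reagents that add atoms: chloromethyl methyl ether (MOMCl), COCCl
Why: Williamson-type O-alkylation (MOM protection) of both phenoxides gives acetals that carry no aryl C–H and tolerate the later borylation, organolithium and carbene steps.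

Step 2
Reactants: 2 2-methoxy-1,3-bis(methoxymethoxy)benzene
Product: 4 4-methoxy-3,5-bis(methoxymethoxy)phenol, via aryl pinacolboronate 3 (not isolated)
Conditions: [Ir(OMe)(cod)]2 (1.5 mol%), dtbpy (3 mol%), B2pin2 (0.7 equiv), THF, 80 °C; then 30% H2O2, aq NaOH, 0 °C → rt
Reagents that add atoms: bis(pinacolato)diboron, CC1(C)OB(OC1(C)C)B1OC(C)(C)C(C)(C)O1 (Bpin of 3); hydrogen peroxide, OO (phenol O of 4)
Why: Sterically controlled Ir-catalysed C–H borylation (Hartwig–Miyaura/Smith–Maleczka) reacts only at C5–H, the one ring C–H with no ortho substituent, and boronate oxidation then gives the phenol.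

Step 3
Reactants: 4 4-methoxy-3,5-bis(methoxymethoxy)phenol
Product: 5 5-(benzyloxy)-2-methoxy-1,3-bis(methoxymethoxy)benzene
Conditions: BnBr (1.1 equiv), K2CO3, DMF, rt
Reagents that add atoms: benzyl bromide, BrCc1ccccc1
Why: Williamson benzylation marks the future O1 as the only hydrogenolysable oxygen on ring A, so it can later be freed while the 5- and 7-oxygens stay blocked.

Step 4
Reactants: 5 5-(benzyloxy)-2-methoxy-1,3-bis(methoxymethoxy)benzene; 6 2-chloro-N-methoxy-N-methylacetamide
Product: 8 1-[2-(benzyloxy)-5-methoxy-4,6-bis(methoxymethoxy)phenyl]-2-chloroethan-1-one, via aryllithium 7 (not isolated)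
Conditions: n-BuLi (1.15 equiv), TMEDA, THF, −20 → 0 °C; then 6, −78 °C; aq NH4Cl
Reagents that add atoms: n-butyllithium, [Li]CCCC (Li of 7)
Why: Directed ortho-metalation between OMOM and OBn (the two ring C–H are equivalent, so one regioisomer) followed by Weinreb ketone synthesis, where the chelated tetrahedral adduct prevents over-addition.

Step 5
Reactants: 8 1-[2-(benzyloxy)-5-methoxy-4,6-bis(methoxymethoxy)phenyl]-2-chloroethan-1-one; 9 4-(benzyloxy)benzaldehyde
Product: 10 1-[2-(benzyloxy)-5-methoxy-4,6-bis(methoxymethoxy)phenyl]-3-[4-(benzyloxy)phenyl]propane-1,3-dione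
Conditions: 9 (1.5 equiv), 3-benzyl-5-(2-hydroxyethyl)-4-methylthiazolium chloride (20 mol%), i-Pr2NEt (2.5 equiv), NaI (10 mol%), 1,4-dioxane, 60 °C, slow addition of 8
Reagents that add atoms: none
Why: Proposed new method: the thiazol-2-ylidene adds to the unhindered aldehyde 9 to give the Breslow intermediate (acyl anion equivalent), whose nucleophilic carbon displaces halide from the SN2-activated α-keto CH2Cl of 8 (enolonium equivalent; its di-ortho-substituted carbonyl is shielded from cross-benzoin attack, and the weak amine base avoids Darzens condensation), and collapse of the adduct releases the carbene and the 1,3-diketone; a competing single-electron reduction of 8 would give enolate plus acyl azolium, which recombine to the same diketone; the closest known reaction types are the NHC-catalysed (Stetter-type umpolung) acylation of activated alkyl halides such as benzyl bromides and the intramolecular NHC SN2 route to chromanones; no stereocentre is formed.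

Step 6
Reactants: 10 1-[2-(benzyloxy)-5-methoxy-4,6-bis(methoxymethoxy)phenyl]-3-[4-(benzyloxy)phenyl]propane-1,3-dione
Product: 13 hispidulin (5,7-dihydroxy-2-(4-hydroxyphenyl)-6-methoxy-4H-chromen-4-one), via debenzylated diketone 11 (not isolated), via bis-MOM flavone 12 (not isolated)
Conditions: H2 (1 atm), 10% Pd/C, EtOAc/MeOH, rt; filter; then conc. HCl, MeOH, 0 → 50 °C
Reagents that add atoms: none
Why: Hydrogenolysis frees only O1 on ring A (and 4'-OH), so the fast acid-catalysed cyclodehydration of the o-hydroxyaryl 1,3-diketone (flavone ring closure) can give only the 6-methoxy isomer before the slower acetal exchange removes the two MOM groups.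

Step 7
Reactants: 13 hispidulin
Product: 14 hispidulin 7-sulfate (4',5-dihydroxy-6-methoxyflavon-7-yl hydrogen sulfate)
Conditions: SO3·pyridine (1.1 equiv), pyridine, 0 °C → rt; RP-C18, H+ exchange
Reagents that add atoms: sulfur trioxide–pyridine complex, [O-]S(=O)(=O)[n+]1ccccc1
Why: Phenol O-sulfation with an SO3–amine complex occurs at 7-OH, the most acidic and nucleophilic phenol (para-conjugated to C4=O), because 5-OH is chelated to the carbonyl and 4'-OH is less acidic (known flavone sulfation order 7 > 4' ≫ 5).

## Compound list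

1 | 2-methoxyresorcinol | COc1c(O)cccc1O | starting material
2 | 2-methoxy-1,3-bis(methoxymethoxy)benzene | COCOc1cccc(OCOC)c1OC | intermediate
3 | 2-[4-methoxy-3,5-bis(methoxymethoxy)phenyl]-4,4,5,5-tetramethyl-1,3,2-dioxaborolane | COCOc1cc(B2OC(C)(C)C(C)(C)O2)cc(OCOC)c1OC | intermediate (not isolated)
4 | 4-methoxy-3,5-bis(methoxymethoxy)phenol | COCOc1cc(O)cc(OCOC)c1OC | intermediate
5 | 5-(benzyloxy)-2-methoxy-1,3-bis(methoxymethoxy)benzene | COCOc1cc(OCc2ccccc2)cc(OCOC)c1OC | intermediate
6 | 2-chloro-N-methoxy-N-methylacetamide | CON(C)C(=O)CCl | starting material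
7 | [2-(benzyloxy)-5-methoxy-4,6-bis(methoxymethoxy)phenyl]lithium | [Li]c1c(OCc2ccccc2)cc(OCOC)c(OC)c1OCOC | intermediate (not isolated)
8 | 1-[2-(benzyloxy)-5-methoxy-4,6-bis(methoxymethoxy)phenyl]-2-chloroethan-1-one | ClCC(=O)c1c(OCc2ccccc2)cc(OCOC)c(OC)c1OCOC | intermediate
9 | 4-(benzyloxy)benzaldehyde | O=Cc1ccc(OCc2ccccc2)cc1 | starting material
10 | 1-[2-(benzyloxy)-5-methoxy-4,6-bis(methoxymethoxy)phenyl]-3-[4-(benzyloxy)phenyl]propane-1,3-dione | O=C(CC(=O)c1ccc(OCc2ccccc2)cc1)c1c(OCc2ccccc2)cc(OCOC)c(OC)c1OCOC | intermediate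
11 | 1-[2-hydroxy-5-methoxy-4,6-bis(methoxymethoxy)phenyl]-3-(4-hydroxyphenyl)propane-1,3-dione | O=C(CC(=O)c1ccc(O)cc1)c1c(O)cc(OCOC)c(OC)c1OCOC | intermediate (not isolated)
12 | 2-(4-hydroxyphenyl)-6-methoxy-5,7-bis(methoxymethoxy)-4H-chromen-4-one | COCOc1cc2oc(-c3ccc(O)cc3)cc(=O)c2c(OCOC)c1OC | intermediate (not isolated)
13 | hispidulin | COc1c(O)cc2oc(-c3ccc(O)cc3)cc(=O)c2c1O | intermediate
14 | hispidulin 7-sulfate | COc1c(OS(=O)(=O)O)cc2oc(-c3ccc(O)cc3)cc(=O)c2c1O | target

## Step count and risks

Total step count: 7. Longest linear sequence: 7 (1 → 14); compounds 6 and 9 are bought.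

The three steps most likely to fail:

**Step 5 (carbene-catalysed acylation of the α-chloroketone).** The carbene can be alkylated irreversibly by 8, and benzoin formation or reduction of 8 may win. Fallback: set out from 8 and use the same two partners with the polarity of 8 inverted by reduction. SmI2 (2.2 equiv, THF, −78 °C) turns 8 into its samarium enolate, which adds to aldehyde 9 in a Reformatsky-type aldol to give racemic 1-[2-(benzyloxy)-5-methoxy-4,6-bis(methoxymethoxy)phenyl]-3-[4-(benzyloxy)phenyl]-3-hydroxypropan-1-one F1. Oxidation of this β-hydroxy ketone with Dess–Martin periodinane or IBX comes back to the route at 10.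

**Step 7 (site-selective sulfation).** 4'-O-sulfate and 7,4'-disulfate may form and are hard to separate as salts. Fallback: set out from 13 and block 4'-OH temporarily. Ac2O/pyridine gives 7,4'-di-O-acetylhispidulin F2 (the chelated 5-OH stays free). PhSH/imidazole in NMP at 0 °C removes only the most labile 7-acetate to give 4'-O-acetylhispidulin F3. SO3·pyridine then sulfates the only reactive phenol to give 4'-O-acetylhispidulin 7-sulfate F4, and NH3/MeOH at 0 °C cleaves the acetate (aryl sulfates are base-stable) and comes back to the route at 14.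

**Step 4 (aryllithium with the chloro-Weinreb amide).** The aryllithium may be consumed by proton transfer or chloride displacement. Fallback: set out from 5, lithiate as before but quench with N-methoxy-N-methylacetamide to give the methyl ketone 1-[2-(benzyloxy)-5-methoxy-4,6-bis(methoxymethoxy)phenyl]ethan-1-one F5. Its lithium enolate (LDA, THF, −78 °C) is then chlorinated electrophilically with TsCl and comes back to the route at 8.

## Further compounds

F1 | step 5 | 1-[2-(benzyloxy)-5-methoxy-4,6-bis(methoxymethoxy)phenyl]-3-[4-(benzyloxy)phenyl]-3-hydroxypropan-1-one (racemic) | O=C(CC(O)c1ccc(OCc2ccccc2)cc1)c1c(OCc2ccccc2)cc(OCOC)c(OC)c1OCOC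
F2 | step 7 | 7,4'-di-O-acetylhispidulin | COc1c(OC(C)=O)cc2oc(-c3ccc(OC(C)=O)cc3)cc(=O)c2c1O
F3 | step 7 | 4'-O-acetylhispidulin | COc1c(O)cc2oc(-c3ccc(OC(C)=O)cc3)cc(=O)c2c1O
F4 | step 7 | 4'-O-acetylhispidulin 7-sulfate | COc1c(OS(=O)(=O)O)cc2oc(-c3ccc(OC(C)=O)cc3)cc(=O)c2c1O
F5 | step 4 | 1-[2-(benzyloxy)-5-methoxy-4,6-bis(methoxymethoxy)phenyl]ethan-1-one | CC(=O)c1c(OCc2ccccc2)cc(OCOC)c(OC)c1OCOC
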